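**Retrosynthetic overview**

1. The target, a pentabromo bis-catechol diarylmethane, is cut at the CH2–aryl bond between the bridging carbon on the fully substituted tribromocatechol ring (ring B: CH2 on C1, Br on C2/C3/C6, OH on C4/C5) and C4 of the dibromocatechol ring (ring A: OH on C1/C2, Br on C3/C6).
2. Ring B enters as its o-quinone 3, which still carries a plain CH3. Acid-triggered tautomerization turns it into a p-quinone methide/benzylic cation that alkylates 3,6-dibromocatechol 4, a leaving-group-free union in which every atom of both partners ends in the product.
3. Enabling feature: in ring B the oxygen on C4 is para to C1, so the C4/C5 o-quinone with a methyl on C1 is a tautomer of the quinone methide at exactly the carbon to be bonded, and ring B has no C–H with which to self-condense. In ring A, C4–H is para to the C1 hydroxyl and equivalent to C5–H by symmetry.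
4. Quinone 3 comes from 4-methylcatechol by ring tribromination and silver(I) oxide oxidation. No ring is formed; both benzene rings are bought as catechols.

Key step: step 3

Remark: the target has no stereocentre and no hindered axis, so it is achiral and the request for a single enantiomer is met by the constitution alone. 3,6-Dibromobenzene-1,2-diol (4) is taken as a catalogue compound.

**Route**

Step 1
Reactants: 1 4-methylbenzene-1,2-diol (4-methylcatechol)
Product: 2 3,4,6-tribromo-5-methylbenzene-1,2-diol
Conditions: Br2 (3.05 equiv), AcOH, 10 °C → rt; aq. NaHSO3 work-up
Reagents that add atoms: bromine, BrBr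
Why: Electrophilic aromatic bromination: each of the three free ring positions is ortho or para to a hydroxyl, so three equivalents of bromine should fill the ring while the methyl group, which needs forcing conditions, stays intact, and the bisulfite wash returns any quinone to the catechol.

Step 2
Reactants: 2 3,4,6-tribromo-5-methylbenzene-1,2-diol
Product: 3 3,4,6-tribromo-5-methylcyclohexa-3,5-diene-1,2-dione (tribromo-methyl-o-benzoquinone)
Conditions: Ag2O (2 equiv), Na2SO4, Et2O, 0 °C, dark; filtration through Celite, cold evaporation, used at once
Reagents that add atoms: none
Why: Two-electron, two-proton oxidation of a catechol to an o-benzoquinone with silver(I) oxide under neutral anhydrous conditions; the ring bears no hydrogen, so the usual Michael and Diels–Alder self-reactions of o-quinones have no site, and without acid or soluble base the methyl group should not yet tautomerize.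

Step 3
Reactants: 3 3,4,6-tribromo-5-methylcyclohexa-3,5-diene-1,2-dione, 4 3,6-dibromobenzene-1,2-diol (3,6-dibromocatechol)
Product: 6 3,6-dibromo-4-[(2,3,6-tribromo-4,5-dihydroxyphenyl)methyl]benzene-1,2-diol (target), via quinone methide 5 (not isolated)
Conditions: TfOH (1.1 equiv), anhydrous HFIP/CH2Cl2 (4:1), 0 °C, until the red quinone colour fades; then 4 (2.5 equiv), 0 °C → rt
Reagents that add atoms: none
Why: Proposed new method: triflic acid in HFIP should protonate the carbonyl that is vinylogous to the methyl group and remove a methyl proton, giving quinone methide 5, whose O-protonated form is the aromatic 2,3,6-tribromo-4,5-dihydroxybenzyl cation, so the tautomerization is driven by aromatization; 4, added once the quinone colour has gone, then attacks this cation through C4 (para to its C1 hydroxyl) in a Friedel–Crafts 1,6-addition and loses a proton to give 6. The closest known reaction types are the isomerization of 4-alkyl-o-quinones to p-quinone methides and the acid/HFIP-promoted Friedel–Crafts benzylation of phenols by p-hydroxybenzyl alcohols and p-quinone methides; new is their merger into a union of a methyl-o-quinone with a second catechol that needs neither oxidant nor leaving group in the coupling flask. No ring is closed and no stereocentre is formed. The step needs C- over O-alkylation (O-benzylation is reversible under acid, the para C–C bond is not), a single site on 4 (its two C–H positions are equivalent by symmetry and each is para to a hydroxyl), mono-alkylation (excess 4, and the remaining C–H of 6 is flanked by bromine and the new benzyl group) and no self-condensation of the electrophile (the tribromo ring has no C–H). Redox selectivity rests on the staging: 4 and 6 are oxidizable catechols, so 4 is added only after the quinone has been converted.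

**Compound list**

1 | 4-methylbenzene-1,2-diol (4-methylcatechol) | Cc1ccc(O)c(O)c1 | starting material
2 | 3,4,6-tribromo-5-methylbenzene-1,2-diol | Cc1c(Br)c(O)c(O)c(Br)c1Br | intermediate
3 | 3,4,6-tribromo-5-methylcyclohexa-3,5-diene-1,2-dione | CC1=C(Br)C(=O)C(=O)C(Br)=C1Br | intermediate
4 | 3,6-dibromobenzene-1,2-diol (3,6-dibromocatechol) | Oc1c(Br)ccc(Br)c1O | starting material
5 | 2,3,5-tribromo-6-hydroxy-4-methylidenecyclohexa-2,5-dien-1-one (2-hydroxy-p-quinone methide, formed in the flask) | C=C1C(Br)=C(O)C(=O)C(Br)=C1Br | intermediate
6 | 3,6-dibromo-4-[(2,3,6-tribromo-4,5-dihydroxyphenyl)methyl]benzene-1,2-diol | Oc1c(Br)cc(Cc2c(Br)c(O)c(O)c(Br)c2Br)c(Br)c1O | target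

**Summary**

Total step count: 3. Longest linear sequence: 3 steps (1 → 2 → 3 → 6); compound 4 enters in the last step.

**Steps most likely to fail**

Step 3 (proposed new method). Enolization toward the methyl group may be slow or incomplete, so that unchanged quinone is still present when the catechol partner is added. Hydrogen transfer between quinone and catechols would then spread the oxidation level over partner and product and cause over-oxidation at the new diarylmethane carbon. The strong acid may also shift bromine between rings. The fallback uses known chemistry without any quinone; it sets out from 2 and comes back at 6. Acetylation of 2 (Ac2O, pyridine) should give 3,4,6-tribromo-5-methyl-1,2-phenylene diacetate F1. Wohl–Ziegler bromination (NBS, AIBN, PhCF3, reflux) should then give 3,4,6-tribromo-5-(bromomethyl)-1,2-phenylene diacetate F2. Acid methanolysis (HCl, MeOH, 50 °C) removes both acetates and solvolyses the now p-hydroxy-activated benzylic bromide to 3,4,6-tribromo-5-(methoxymethyl)benzene-1,2-diol F3. Friedel–Crafts benzylation of 4 with this ether (cat. TfOH, HFIP, rt) should give 6.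

Step 2. The oxidation level may be lost before the coupling, through tautomerization or decomposition of the quinone on the silver oxide surface or during concentration, or the oxidation may stall. The fallback stores the oxidation level in a benzylic C–Br bond instead of an isolated quinone; it sets out from 2 and comes back at 6. Side-chain bromination of 2 with one further equivalent of Br2 (AcOH or 1,2-dichloroethane, 60–80 °C) is the pseudobromide formation known for polybromo-p-cresols: ipso-bromination para to the hydroxyl, loss of HBr to the quinone methide and re-addition of HBr. It should give 3,4,6-tribromo-5-(bromomethyl)benzene-1,2-diol F4, which should alkylate 4 in HFIP at rt (quinone-methide Friedel–Crafts with loss of HBr) to give 6.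

Step 1. Bromination may stop short at the crowded position between hydroxyl and methyl, or bromine may oxidize the electron-rich catechol to quinone-derived by-products. The fallback brominates with the hydroxyls masked; it sets out from 1 and comes back at 2. O-Methylation (MeI, K2CO3, acetone) should give 1,2-dimethoxy-4-methylbenzene F5. Exhaustive bromination (excess Br2, cat. Fe, CH2Cl2/AcOH) should give 1,2,4-tribromo-5,6-dimethoxy-3-methylbenzene F6, and BBr3 demethylation (CH2Cl2, −78 °C → rt) returns 2.

**Further compounds**

F1 | step 3 | 3,4,6-tribromo-5-methyl-1,2-phenylene diacetate | Cc1c(Br)c(OC(C)=O)c(OC(C)=O)c(Br)c1Br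
F2 | step 3 | 3,4,6-tribromo-5-(bromomethyl)-1,2-phenylene diacetate | BrCc1c(Br)c(OC(C)=O)c(OC(C)=O)c(Br)c1Br
F3 | step 3 | 3,4,6-tribromo-5-(methoxymethyl)benzene-1,2-diol | COCc1c(Br)c(O)c(O)c(Br)c1Br
F4 | step 2 | 3,4,6-tribromo-5-(bromomethyl)benzene-1,2-diol | BrCc1c(Br)c(O)c(O)c(Br)c1Br
F5 | step 1 | 1,2-dimethoxy-4-methylbenzene | COc1ccc(C)cc1OC
F6 | step 1 | 1,2,4-tribromo-5,6-dimethoxy-3-methylbenzene | COc1c(Br)c(C)c(Br)c(Br)c1OC
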